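The target is disconnected at O1–C2 and C3–OH of the flavonol pyranone (ring C). This leads to an unprotected E-2'-hydroxychalcone whose resorcinol ring A already carries the finished 5-hydroxy-7-methoxyflavone through the C6–C3' biaryl bond. One treatment with alkaline hydrogen peroxide closes ring C, installs the 3-hydroxyl and aromatises the pyranone, giving the target directly. The step exploits the hydrogen at flavonol C5 (chalcone C6'), which favours six-ring over aurone closure, and the flavone C2=C3 bond (ring F), a deactivated vinylogous ester that needs no oxidation. The chalcone is assembled convergently by Suzuki coupling of a flavone boronate with a bromochalcone, so the flavone never meets concentrated alkali.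

Key step: step 7

Remark: the flavonol unit has rings A (benzo), C (pyranone) and B (4-methoxyphenyl), and the flavone unit has rings D (benzo), F (pyranone) and E (aryl ring at the biaryl bond); the biaryl axis has only two ortho substituents and is taken as freely rotating, so the target has no stereogenic element, and transient 12 is racemic (one enantiomer drawn).

Step 1
Reactants: 1 3-bromo-4-methoxybenzoic acid
Product: 2 3-bromo-4-methoxybenzoyl chloride
Conditions: SOCl2 (2 equiv), DMF (cat.), toluene, 80 °C; evaporate
Reagents that add atoms: thionyl chloride, O=S(Cl)Cl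
Why: Standard acid chloride formation through the acyl chlorosulfite with DMF (Vilsmeier-type) catalysis, in which the aryl bromide and the methyl ether are inert and all by-products are gases.

Step 2
Reactants: 2 3-bromo-4-methoxybenzoyl chloride; 3 2',6'-dihydroxy-4'-methoxyacetophenone
Product: 5 3'-bromo-5-hydroxy-4',7-dimethoxyflavone, via β-diketone 4 (not isolated)
Conditions: 3, LiN(SiMe3)2 (4.2 equiv), THF, −78 to −10 °C; 2, −78 °C to rt; aq HCl quench, crude extract concentrated; then H2SO4 (cat.), AcOH, 100 °C
Reagents that add atoms: none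
Why: Direct C-aroylation of the lithium trianion of a dihydroxyacetophenone (the one-flask equivalent of the Baker–Venkataraman diketone synthesis) followed by acid cyclodehydration works because the ketone enolate outruns the two lithium phenoxides as nucleophile, which avoids the double O-acylation and 3-aroylflavone formation typical of 2',6'-dihydroxy ketones, and because the symmetry of ring D makes both hydroxyls lead to the same 5-hydroxy-7-methoxyflavone.

Step 3
Reactants: 5 3'-bromo-5-hydroxy-4',7-dimethoxyflavone
Product: 6 5-hydroxy-4',7-dimethoxyflavone-3'-boronic acid pinacol ester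
Conditions: B2pin2 (1.3 equiv), Pd(dppf)Cl2 (5 mol%), KOAc (3 equiv), 1,4-dioxane, 90 °C, Ar
Reagents that add atoms: bis(pinacolato)diboron, CC1(C)OB(OC1(C)C)B1OC(C)(C)C(C)(C)O1
Why: Miyaura borylation, in which zerovalent palladium inserts into the C3'–Br bond of ring E and the acetato complex transmetallates with B2pin2, tolerates the substrate because KOAc is too weak to ionise the hydrogen-bonded 5-OH or to start Suzuki homocoupling.

Step 4
Reactants: 7 2',4'-dihydroxyacetophenone
Product: 8 5'-bromo-2',4'-dihydroxyacetophenone
Conditions: NBS (1.0 equiv), MeCN, 0 °C to rt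
Reagents that add atoms: N-bromosuccinimide, O=C1CCC(=O)N1Br
Why: Electrophilic aromatic bromination of resacetophenone takes place at C5, para to the 2-OH and ortho to the 4-OH, in preference to the crowded C3 between the two oxygens, and one equivalent of NBS in the cold limits dibromination.

Step 5
Reactants: 8 5'-bromo-2',4'-dihydroxyacetophenone; 9 4-methoxybenzaldehyde
Product: 10 (E)-5'-bromo-2',4'-dihydroxy-4-methoxychalcone
Conditions: KOH (50% aq, 10 equiv), EtOH, 0 °C to rt, 48 h; then cold 2 M HCl
Reagents that add atoms: none
Why: Claisen–Schmidt condensation with excess concentrated KOH enolises even the phenoxide-deactivated ketone, the non-enolisable aldehyde 9 carries no acidic group, E1cB loss of water gives the conjugated E-alkene under thermodynamic control, and running it on this small fragment spares the flavone any contact with concentrated alkali.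

Step 6
Reactants: 6 5-hydroxy-4',7-dimethoxyflavone-3'-boronic acid pinacol ester; 10 (E)-5'-bromo-2',4'-dihydroxy-4-methoxychalcone
Product: 11 (E)-1-{2,4-dihydroxy-5-[5-(5-hydroxy-7-methoxy-4-oxo-4H-chromen-2-yl)-2-methoxyphenyl]phenyl}-3-(4-methoxyphenyl)prop-2-en-1-one
Conditions: Pd(OAc)2 (5 mol%), SPhos (10 mol%), K3PO4 (6 equiv), 1,4-dioxane–H2O 4:1, 80 °C, Ar; then cold 1 M HCl to pH 4
Reagents that add atoms: none
Why: Suzuki–Miyaura coupling with the bulky electron-rich SPhos ligand promotes oxidative addition to the electron-rich bromophenoxide and reductive elimination to the doubly ortho-substituted C6–C3' biaryl, K3PO4 is dosed to cover the three phenols, and the enone, a poor acceptor while its aryl ketone is a phenoxide, should come through with its E geometry intact.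

Step 7
Reactants: 11 (E)-1-{2,4-dihydroxy-5-[5-(5-hydroxy-7-methoxy-4-oxo-4H-chromen-2-yl)-2-methoxyphenyl]phenyl}-3-(4-methoxyphenyl)prop-2-en-1-one
Product: 13 target, via trans-dihydroflavonol 12 (not isolated)
Conditions: 30% aq H2O2 (6 equiv), 2 M aq NaOH (8 equiv), MeOH, 0 °C to rt; then 1 M HCl to pH 3
Reagents that add atoms: hydrogen peroxide, OO
Why: Algar–Flynn–Oyamada oxidation of a 2'-hydroxychalcone, a known reaction type that is applied here to a chalcone bearing a flavone, whose three phenoxides also keep it dissolved in aqueous methanol. Hydroperoxide attacks the enone either by Weitz–Scheffer epoxidation, after which the 2'-phenoxide opens the epoxide at the benzylic Cβ (6-endo-tet), or after a 6-endo-trig oxa-Michael closure whose enolate is hydroxylated at Cα; both paths form O1–C2 and C3–O, close ring C and meet at trans-dihydroflavonol 12. Enolisation of 12 and a second equivalent of peroxide remove the hydrogens at C2 and C3 to give the aromatic pyranone, so the two transient stereocentres disappear and need no control. The selectivity needed is six-ring (flavonol) over five-ring (aurone, 5-exo attack at Cα) closure; it is secured by the hydrogen at chalcone C6' (flavonol C5), which leaves the aroyl group coplanar and unhindered, and by the 4-methoxyphenyl ring B, which makes Cβ the more electrophilic epoxide carbon. Chemoselectivity rests on ring F being a vinylogous ester that the neighbouring 5-phenoxide deactivates further, so its C2=C3 bond should resist HOO− at or below room temperature. Cold addition, a limited excess of peroxide and prompt acidification protect the product enol from oxidative cleavage.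

Compound list
1 | 3-bromo-4-methoxybenzoic acid | COc1ccc(C(=O)O)cc1Br | starting material
2 | 3-bromo-4-methoxybenzoyl chloride | COc1ccc(C(=O)Cl)cc1Br | intermediate
3 | 2',6'-dihydroxy-4'-methoxyacetophenone | CC(=O)c1c(O)cc(OC)cc1O | starting material
4 | 1-(3-bromo-4-methoxyphenyl)-3-(2,6-dihydroxy-4-methoxyphenyl)propane-1,3-dione | COc1ccc(C(=O)CC(=O)c2c(O)cc(OC)cc2O)cc1Br | intermediate
5 | 2-(3-bromo-4-methoxyphenyl)-5-hydroxy-7-methoxy-4H-chromen-4-one (3'-bromo-5-hydroxy-4',7-dimethoxyflavone) | COc1ccc(-c2cc(=O)c3c(O)cc(OC)cc3o2)cc1Br | intermediate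
6 | 5-hydroxy-7-methoxy-2-[4-methoxy-3-(4,4,5,5-tetramethyl-1,3,2-dioxaborolan-2-yl)phenyl]-4H-chromen-4-one | COc1ccc(-c2cc(=O)c3c(O)cc(OC)cc3o2)cc1B1OC(C)(C)C(C)(C)O1 | intermediate
7 | 2',4'-dihydroxyacetophenone | CC(=O)c1ccc(O)cc1O | starting material
8 | 5'-bromo-2',4'-dihydroxyacetophenone | CC(=O)c1cc(Br)c(O)cc1O | intermediate
9 | 4-methoxybenzaldehyde | COc1ccc(C=O)cc1 | starting material
10 | (E)-1-(5-bromo-2,4-dihydroxyphenyl)-3-(4-methoxyphenyl)prop-2-en-1-one | COc1ccc(/C=C/C(=O)c2cc(Br)c(O)cc2O)cc1 | intermediate
11 | (E)-1-{2,4-dihydroxy-5-[5-(5-hydroxy-7-methoxy-4-oxo-4H-chromen-2-yl)-2-methoxyphenyl]phenyl}-3-(4-methoxyphenyl)prop-2-en-1-one | COc1ccc(/C=C/C(=O)c2cc(-c3cc(-c4cc(=O)c5c(O)cc(OC)cc5o4)ccc3OC)c(O)cc2O)cc1 | intermediate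
12 | rac-(2R,3R)-3,7-dihydroxy-6-[5-(5-hydroxy-7-methoxy-4-oxo-4H-chromen-2-yl)-2-methoxyphenyl]-2-(4-methoxyphenyl)chroman-4-one (trans, one enantiomer drawn) | COc1ccc(cc1)[C@@H]1[C@@H](O)C(=O)c2cc(-c3cc(-c4cc(=O)c5c(O)cc(OC)cc5o4)ccc3OC)c(O)cc2O1 | intermediate
13 | 3,7-dihydroxy-6-[5-(5-hydroxy-7-methoxy-4-oxo-4H-chromen-2-yl)-2-methoxyphenyl]-2-(4-methoxyphenyl)-4H-chromen-4-one | COc1ccc(-c2oc3cc(O)c(-c4cc(-c5cc(=O)c6c(O)cc(OC)cc6o5)ccc4OC)cc3c(=O)c2O)cc1 | target

Total step count: 7. Longest linear sequence: 5 steps (steps 1, 2, 3, 6, 7, from 1). The second branch (steps 4 and 5) joins at step 6.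

Steps most likely to fail

Step 7. Several processes could spoil the oxidation:
- Hydroperoxide may attack only slowly an enone whose carbonyl is deactivated by the 4'-phenoxide.
- Dakin-type addition at the ketone with aryl migration may compete.
- Hydroxide or hydroperoxide may slowly open flavone ring F.
- The product enol may be cleaved on long exposure.

The fallback moves the peroxide step ahead of the fragment union, so the flavone never meets the oxidant. It sets out from bromochalcone 10.
- Algar–Flynn–Oyamada oxidation (H2O2, NaOH, MeOH, 0 °C to rt) should give 6-bromo-3,7-dihydroxy-4'-methoxyflavone F1.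
- Double benzylation (BnBr, K2CO3, DMF) should give 3,7-bis(benzyloxy)-6-bromo-4'-methoxyflavone F2, which removes the palladium-chelating flavonol motif.
- Suzuki coupling with boronate 6 (Pd(OAc)2, SPhos, K3PO4, dioxane–H2O) should give the 3,7-di-O-benzyl derivative of the target, F3.
- Hydrogenolysis (H2, 1 atm, Pd/C, THF–MeOH) rejoins the route at target 13.

Step 6. Hot aqueous base may isomerise the 2'-hydroxychalcone to its flavanone or cleave it by retro-aldol reaction. Protodeboronation of the ortho-methoxy boronate may also outrun a slow oxidative addition. The fallback introduces the enone only after the coupling. It sets out from bromoketone 8 and boronate 6. The same catalyst system should give the biaryl ketone 1-{2,4-dihydroxy-5-[5-(5-hydroxy-7-methoxy-4-oxo-4H-chromen-2-yl)-2-methoxyphenyl]phenyl}ethanone F4. Claisen–Schmidt condensation of F4 with aldehyde 9 (KOH, EtOH, rt, with the flavone held as its 5-phenoxide) rejoins the route at chalcone 11.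

Step 5. The doubly deprotonated ketone may enolise and condense slowly. Cannizzaro consumption of the aldehyde and incomplete conversion may then take over. The fallback masks the deactivating 4-hydroxyl. It sets out from 8.
- MOMCl with K2CO3 in acetone etherifies only the non-chelated 4-OH and should give 1-[5-bromo-2-hydroxy-4-(methoxymethoxy)phenyl]ethanone F5.
- Condensation with 9 (KOH, EtOH, rt) should give (E)-1-[5-bromo-2-hydroxy-4-(methoxymethoxy)phenyl]-3-(4-methoxyphenyl)prop-2-en-1-one F6.
- Mild acetal cleavage (HCl, MeOH, 40 °C) rejoins the route at bromochalcone 10.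

Further compounds
F1 | step 7 | 6-bromo-3,7-dihydroxy-2-(4-methoxyphenyl)-4H-chromen-4-one | COc1ccc(-c2oc3cc(O)c(Br)cc3c(=O)c2O)cc1
F2 | step 7 | 3,7-bis(benzyloxy)-6-bromo-2-(4-methoxyphenyl)-4H-chromen-4-one | COc1ccc(-c2oc3cc(OCc4ccccc4)c(Br)cc3c(=O)c2OCc2ccccc2)cc1
F3 | step 7 | 3,7-di-O-benzyl derivative of the target | COc1ccc(-c2oc3cc(OCc4ccccc4)c(-c4cc(-c5cc(=O)c6c(O)cc(OC)cc6o5)ccc4OC)cc3c(=O)c2OCc2ccccc2)cc1
F4 | step 6 | 1-{2,4-dihydroxy-5-[5-(5-hydroxy-7-methoxy-4-oxo-4H-chromen-2-yl)-2-methoxyphenyl]phenyl}ethanone | CC(=O)c1cc(-c2cc(-c3cc(=O)c4c(O)cc(OC)cc4o3)ccc2OC)c(O)cc1O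
F5 | step 5 | 1-[5-bromo-2-hydroxy-4-(methoxymethoxy)phenyl]ethanone | CC(=O)c1cc(Br)c(OCOC)cc1O
F6 | step 5 | (E)-1-[5-bromo-2-hydroxy-4-(methoxymethoxy)phenyl]-3-(4-methoxyphenyl)prop-2-en-1-one | COCOc1cc(O)c(C(=O)/C=C/c2ccc(OC)cc2)cc1Br
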